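## Retrosynthetic overview

1. Target 15 comes from its acetonide 14 by hydrolysis. 14 is made in one operation from orcinol 11 and the terpenoid aldehyde 10: a C-alkenylation at the orcinol carbon between the two hydroxyls forms C4–C4a, then an oxa-6π ring closure steered by a chiral phosphate forms O1–C2 and the quaternary (S)-C2 centre.
2. Enabling feature: the ring O1–C2–C3=C4–C4a–C8a is a 2H-pyran fused to the orcinol ring, with C4a lying between the two oxygen-bearing carbons C5 and C8a. It is therefore the electrocyclisation product of a vinyl o-quinone methide (O1=C8a–C4a=C4–C3=C2), and the two equivalent phenol oxygens of orcinol make the closure regiochemically degenerate.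
3. The step is stereoconvergent: E/Z and α,β/β,γ isomers of 10 all enter one iminium/dienamine pool. 10 comes from cross-metathesis of the allyl compound 7 with isoprenol 8, then oxidation.
4. 7 comes from diol 6, made by equatorial hydroxymethyl addition to ketone 4 (sets the carbinol centre). 4 comes from Pd-catalysed decarboxylative asymmetric allylation of enol carbonate 3 (sets the ring CH centre), and 3 from 3-methylcyclohex-2-en-1-one 1.
5. Ring order: the cyclohexane (in 1) and the benzene ring (in 11) are bought; the pyran ring is the only skeletal ring made and is closed last. The dioxolane of 7–14 is a protecting ring, removed in step 8.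

Key step: step 7

Assumption: the sense of induction of the chiral ligand in step 2 and of the chiral phosphate in step 7 cannot be predicted with certainty for these substrates; the enantiomer of the ligand is chosen by a pilot run so that the drawn configuration is formed, while the antipode written for the phosphate is a provisional choice and is to be exchanged for its mirror image if a pilot run gives the opposite configuration.

## Route

Step 1
Reactants: 1 3-methylcyclohex-2-en-1-one
Product: 3 prop-2-en-1-yl 3,3-dimethylcyclohex-1-en-1-yl carbonate, via bromomagnesium 3,3-dimethylcyclohex-1-en-1-olate 2 (not isolated)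
Conditions: MeMgBr, CuBr·SMe2 (5 mol%), THF, −20 °C; then DMPU, allyl chloroformate, −78 °C → rt
Reagents that add atoms: methylmagnesium bromide, C[Mg]Br; allyl chloroformate, C=CCOC(=O)Cl
Why: Copper-catalysed conjugate addition builds the gem-dimethyl carbon and gives the regiodefined enolate 2, whose hindered α-carbon and the hard chloroformate in a dipolar solvent should favour O-acylation to the enol carbonate (conjugate addition/enolate trapping).

Step 2
Reactants: 3 prop-2-en-1-yl 3,3-dimethylcyclohex-1-en-1-yl carbonate
Product: 4 (2S)-3,3-dimethyl-2-(prop-2-en-1-yl)cyclohexan-1-one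
Conditions: Pd2(dba)3 (2.5 mol%), ANDEN-phenyl Trost ligand (5.5 mol%; the antipode that gives the (S)-ketone), 1,4-dioxane, 23 °C
Reagents that add atoms: none
Why: In this Pd-catalysed decarboxylative asymmetric allylic alkylation of an allyl enol carbonate, ionisation and loss of CO2 give a π-allyl-Pd/enolate pair under neutral conditions, the chiral ligand selects the enolate face so that C2 should form as (S), and the neighbouring quaternary carbon slows enolisation of the α-tertiary ketone.

Step 3
Reactants: 4 (2S)-3,3-dimethyl-2-(prop-2-en-1-yl)cyclohexan-1-one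
Product: 6 (1R,2S)-1-(hydroxymethyl)-3,3-dimethyl-2-(prop-2-en-1-yl)cyclohexan-1-ol, via β-hydroxysilane 5 (not isolated)
Conditions: (i-PrO)Me2SiCH2MgCl (from the chloride and Mg), THF, 0 °C → rt; aq. NH4Cl; crude 5, KF, KHCO3, 30% H2O2, THF/MeOH, 40 °C
Reagents that add atoms: [(isopropoxy)dimethylsilyl]methylmagnesium chloride, CC(C)O[Si](C)(C)C[Mg]Cl; hydrogen peroxide, OO
Why: In this Tamao hydroxymethylation the axial 3-methyl group blocks axial attack, so the Grignard reagent should enter equatorially and trans to the equatorial allyl group, which sets C1 as (R) with the tertiary OH cis to the side chain, and the C–Si oxidation does not touch a stereocentre.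

Step 4
Reactants: 6 (1R,2S)-1-(hydroxymethyl)-3,3-dimethyl-2-(prop-2-en-1-yl)cyclohexan-1-ol
Product: 7 (5R,6S)-2,2,7,7-tetramethyl-6-(prop-2-en-1-yl)-1,3-dioxaspiro[4.5]decane
Conditions: 2,2-dimethoxypropane, PPTS (cat.), CH2Cl2, rt
Reagents that add atoms: 2,2-dimethoxypropane, COC(C)(C)OC
Why: Acid-catalysed transketalisation closes the dioxolane on the 1,2-diol and protects both hydroxyls for the oxidation in step 6 and the annulation in step 7.

Step 5
Reactants: 7 (5R,6S)-2,2,7,7-tetramethyl-6-(prop-2-en-1-yl)-1,3-dioxaspiro[4.5]decane; 8 3-methylbut-3-en-1-ol (isoprenol)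
Product: 9 3-methyl-5-[(5R,6S)-2,2,7,7-tetramethyl-1,3-dioxaspiro[4.5]decan-6-yl]pent-3-en-1-ol (E/Z mixture)
Conditions: Hoveyda–Grubbs II catalyst (5 mol%), 8 (5 equiv), CH2Cl2, 40 °C
Reagents that add atoms: none
Why: Olefin cross-metathesis of a terminal alkene with an excess of a 1,1-disubstituted alkene should give the trisubstituted alkene, driven by loss of ethene, and its geometry is of no consequence for step 7.

Step 6
Reactants: 9 3-methyl-5-[(5R,6S)-2,2,7,7-tetramethyl-1,3-dioxaspiro[4.5]decan-6-yl]pent-3-en-1-ol (E/Z mixture)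
Product: 10 3-methyl-5-[(5R,6S)-2,2,7,7-tetramethyl-1,3-dioxaspiro[4.5]decan-6-yl]pent-3-enal (E/Z mixture)
Conditions: Dess–Martin periodinane, NaHCO3, CH2Cl2, 0 °C → rt; used crude
Reagents that add atoms: none
Why: Buffered Dess–Martin oxidation of the primary alcohol should give the β,γ-unsaturated aldehyde without loss of the acetonide, and any drift of the double bond into conjugation is harmless.

Step 7
Reactants: 10 3-methyl-5-[(5R,6S)-2,2,7,7-tetramethyl-1,3-dioxaspiro[4.5]decan-6-yl]pent-3-enal (E/Z mixture); 11 orcinol (5-methylbenzene-1,3-diol)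
Product: 14 (2S)-2,7-dimethyl-2-{2-[(5R,6S)-2,2,7,7-tetramethyl-1,3-dioxaspiro[4.5]decan-6-yl]ethyl}-2H-chromen-5-ol, via conjugated pent-2-enal isomer 12 (not isolated), via vinyl o-quinone methide 13 (not isolated)
Conditions: 11 (2 equiv), (R)-TRIP phosphoric acid (10 mol%), t-BuNH2 (10 mol%), toluene/cyclopentyl methyl ether, 5 Å MS, 50 °C
Reagents that add atoms: none
Why: Proposed new method: the ammonium phosphate turns 10 and its conjugated isomer 12 (all E/Z forms) into one equilibrating iminium/dienamine pool, C2 of orcinol (the carbon between the two hydroxyls) adds to the iminium carbon to form C4–C4a, loss of the amine gives the vinyl o-quinone methide 13, and its ring closure forms O1–C2. The closest known reactions are the amine-salt-mediated formal oxa-[3+3] annulation of resorcinols with citral or farnesal (no control at C2), the closure of o-hydroxyaryl allyl cations to 2H-chromenes inside chiral phosphate contact ion pairs, and enantioconvergent iminium catalysis of E/Z enal mixtures with chiral phosphate counter-anions; new is catalyst control of a quaternary Me/CH2R centre in this annulation. The pyran ring closes by a thermal disrotatory oxa-6π electrocyclisation of the 1-oxatriene, formally a 6-endo attack of the phenolic oxygen on the allyl terminus. The only new stereocentre, C2, is set by the chiral phosphate, which is hydrogen-bonded or ion-paired to the carbonyl oxygen of 13 and so chooses the helical sense of the closure; the cyclohexane centres are too remote to interfere, and because every step before the closure is reversible all isomers of the aldehyde should drain through the one favoured transition state (Curtin–Hammett). The step needs 1,2- rather than 1,4-addition of the arene, secured by the fully substituted β-carbon of the enal, and attack at C2 rather than C4 of orcinol, which amine conditions favour and after which the two flanking hydroxyls are equivalent so that only one pyran ring can form; the excess of 11 suppresses a second annulation.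

Step 8
Reactants: 14 (2S)-2,7-dimethyl-2-{2-[(5R,6S)-2,2,7,7-tetramethyl-1,3-dioxaspiro[4.5]decan-6-yl]ethyl}-2H-chromen-5-ol
Product: 15 (1R,2S)-2-{2-[(2S)-5-hydroxy-2,7-dimethyl-2H-chromen-2-yl]ethyl}-1-(hydroxymethyl)-3,3-dimethylcyclohexan-1-ol
Conditions: AcOH/THF/H2O (3:1:1), 40 °C
Reagents that add atoms: none
Why: Mild aqueous-acid hydrolysis should cleave the spiro acetonide while the 2H-chromene, its allylic aryl ether centre C2 and the tertiary alcohol survive, and no stereocentre is touched.

## Compound list

1 | 3-methylcyclohex-2-en-1-one | CC1=CC(=O)CCC1 | starting material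
2 | bromomagnesium 3,3-dimethylcyclohex-1-en-1-olate | Br[Mg]OC1=CC(C)(C)CCC1 | intermediate
3 | prop-2-en-1-yl 3,3-dimethylcyclohex-1-en-1-yl carbonate | C=CCOC(=O)OC1=CC(C)(C)CCC1 | intermediate
4 | (2S)-3,3-dimethyl-2-(prop-2-en-1-yl)cyclohexan-1-one | C=CC[C@H]1C(C)(C)CCCC1=O | intermediate
5 | (1R,2S)-1-{[dimethyl(propan-2-yloxy)silyl]methyl}-3,3-dimethyl-2-(prop-2-en-1-yl)cyclohexan-1-ol | C=CC[C@H]1C(C)(C)CCC[C@]1(O)C[Si](C)(C)OC(C)C | intermediate
6 | (1R,2S)-1-(hydroxymethyl)-3,3-dimethyl-2-(prop-2-en-1-yl)cyclohexan-1-ol | C=CC[C@H]1C(C)(C)CCC[C@]1(O)CO | intermediate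
7 | (5R,6S)-2,2,7,7-tetramethyl-6-(prop-2-en-1-yl)-1,3-dioxaspiro[4.5]decane | C=CC[C@H]1C(C)(C)CCC[C@@]12OC(C)(C)OC2 | intermediate
8 | 3-methylbut-3-en-1-ol (isoprenol) | CC(=C)CCO | starting material
9 | 3-methyl-5-[(5R,6S)-2,2,7,7-tetramethyl-1,3-dioxaspiro[4.5]decan-6-yl]pent-3-en-1-ol (E/Z mixture) | OCCC(C)=CC[C@H]1C(C)(C)CCC[C@@]12OC(C)(C)OC2 | intermediate
10 | 3-methyl-5-[(5R,6S)-2,2,7,7-tetramethyl-1,3-dioxaspiro[4.5]decan-6-yl]pent-3-enal (E/Z mixture) | O=CCC(C)=CC[C@H]1C(C)(C)CCC[C@@]12OC(C)(C)OC2 | intermediate
11 | orcinol (5-methylbenzene-1,3-diol) | Cc1cc(O)cc(O)c1 | starting material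
12 | 3-methyl-5-[(5R,6S)-2,2,7,7-tetramethyl-1,3-dioxaspiro[4.5]decan-6-yl]pent-2-enal (E/Z mixture) | O=CC=C(C)CC[C@H]1C(C)(C)CCC[C@@]12OC(C)(C)OC2 | intermediate
13 | 5-hydroxy-3-methyl-6-{3-methyl-5-[(5R,6S)-2,2,7,7-tetramethyl-1,3-dioxaspiro[4.5]decan-6-yl]pent-2-en-1-ylidene}cyclohexa-2,4-dien-1-one | O=C1C=C(C)C=C(O)C1=CC=C(C)CC[C@H]2C(C)(C)CCC[C@@]23OC(C)(C)OC3 | intermediate
14 | (2S)-2,7-dimethyl-2-{2-[(5R,6S)-2,2,7,7-tetramethyl-1,3-dioxaspiro[4.5]decan-6-yl]ethyl}-2H-chromen-5-ol | Cc1cc(O)c2c(c1)O[C@@](C)(CC[C@H]1C(C)(C)CCC[C@@]13OC(C)(C)OC3)C=C2 | intermediate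
15 | (1R,2S)-2-{2-[(2S)-5-hydroxy-2,7-dimethyl-2H-chromen-2-yl]ethyl}-1-(hydroxymethyl)-3,3-dimethylcyclohexan-1-ol | Cc1cc(O)c2c(c1)O[C@@](C)(CC[C@H]1C(C)(C)CCC[C@]1(O)CO)C=C2 | target

## Step count and risks

Total step count: 8. Longest linear sequence: 8 steps (1 → 15).

Steps most likely to fail:

1. Step 7 (proposed new method). The facial discrimination at the forming quaternary C2 may be weak, so that the ring closes to both C2 configurations; C-attack at C4 of orcinol would give the regioisomeric chromene. Fallback with known chemistry: it sets out from 10. DBU moves the double bond into conjugation, and the (2E)-3-methyl-5-[(5R,6S)-2,2,7,7-tetramethyl-1,3-dioxaspiro[4.5]decan-6-yl]pent-2-enal F1 is taken out by chromatography, the Z form being re-equilibrated with a trace of amine and recycled. Luche reduction (NaBH4, CeCl3, MeOH) gives the (2E)-3-methyl-5-[(5R,6S)-2,2,7,7-tetramethyl-1,3-dioxaspiro[4.5]decan-6-yl]pent-2-en-1-ol F2. Acidic alumina in hot 1,2-dichloroethane promotes ortho-allylation of orcinol 11 at the carbon between the hydroxyls to give 5-methyl-2-{(2E)-3-methyl-5-[(5R,6S)-2,2,7,7-tetramethyl-1,3-dioxaspiro[4.5]decan-6-yl]pent-2-en-1-yl}benzene-1,3-diol F3. An enantioselective Pd(II)-catalysed 6-endo Wacker-type oxidative cyclisation (Pd(OCOCF3)2, i-Pr-SPRIX, p-benzoquinone, CH2Cl2), a reaction type established for 2-geranylphenols, then closes the pyran ring, and the route is rejoined at 14.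

2. Step 2. Proton transfer between palladium enolates may erode the enantiopurity of the α-tertiary ketone or lead to double allylation. Fallback: it sets out from 1. The enolate 2, made as in step 1, is C-allylated with allyl iodide in THF/DMPU to rac-3,3-dimethyl-2-(prop-2-en-1-yl)cyclohexan-1-one F4, and the enantiomers are separated by preparative chromatography on a chiral phase (SFC); the (S)-enantiomer is 4, where the route is rejoined.

3. Step 3. The basic Grignard reagent may enolise the hindered ketone (return of 4, erosion at C2), and attack may not be fully equatorial, which would give the C1 epimer. Fallback: it sets out from 4. Chloromethyllithium, generated in situ (ICH2Cl, MeLi·LiBr, THF, −78 °C), is a small and weakly basic carbenoid that should add equatorially to give lithium (1R,2S)-1-(chloromethyl)-3,3-dimethyl-2-(prop-2-en-1-yl)cyclohexan-1-olate F5, which closes on warming to (3R,4S)-5,5-dimethyl-4-(prop-2-en-1-yl)-1-oxaspiro[2.5]octane F6. Hydroxide opens the epoxide at its CH2 terminus (KOH, DMSO/H2O, 90 °C), and the route is rejoined at 6.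

## Further compounds

F1 | step 7 | (2E)-3-methyl-5-[(5R,6S)-2,2,7,7-tetramethyl-1,3-dioxaspiro[4.5]decan-6-yl]pent-2-enal | O=C/C=C(\C)CC[C@H]1C(C)(C)CCC[C@@]12OC(C)(C)OC2
F2 | step 7 | (2E)-3-methyl-5-[(5R,6S)-2,2,7,7-tetramethyl-1,3-dioxaspiro[4.5]decan-6-yl]pent-2-en-1-ol | OC/C=C(\C)CC[C@H]1C(C)(C)CCC[C@@]12OC(C)(C)OC2
F3 | step 7 | 5-methyl-2-{(2E)-3-methyl-5-[(5R,6S)-2,2,7,7-tetramethyl-1,3-dioxaspiro[4.5]decan-6-yl]pent-2-en-1-yl}benzene-1,3-diol | Cc1cc(O)c(C/C=C(\C)CC[C@H]2C(C)(C)CCC[C@@]23OC(C)(C)OC3)c(O)c1
F4 | step 2 | rac-3,3-dimethyl-2-(prop-2-en-1-yl)cyclohexan-1-one | C=CCC1C(=O)CCCC1(C)C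
F5 | step 3 | lithium (1R,2S)-1-(chloromethyl)-3,3-dimethyl-2-(prop-2-en-1-yl)cyclohexan-1-olate | [Li+].C=CC[C@H]1C(C)(C)CCC[C@]1([O-])CCl
F6 | step 3 | (3R,4S)-5,5-dimethyl-4-(prop-2-en-1-yl)-1-oxaspiro[2.5]octane | C=CC[C@H]1C(C)(C)CCC[C@]12CO2
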